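The numbers were chosen freely; what happens was integrated by code.

In a one-step world you would read one rate constant and know when to stop. Here substrate passes through open intermediate to product, catalyst serves both steps, and you have to choose the time and the catalyst charge of your next run.

    substrate + free catalyst → free catalyst + open intermediate (k1 = 60.6 /M/s)
    free catalyst + open intermediate ⇌ catalyst intermediate (K2 = 3100 /M, k2 = 299 /M/s)
    reagent + catalyst intermediate → free catalyst + product (k3 = 1140 /M/s)
    gas ⇌ reagent, rate k4*(csat - [reagent]) (k4 = 0.211 /s, csat = 4.8 mM)

common to all: substrate 10 mM; gas 4.8 mM (held); free catalyst 0.5 mol%
- Wednesday's: time 1.5 min
- Monday's: time 3.0 min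
- Friday's: time 6.0 min

- at the start none of reagent is dissolved
- run time (Wednesday's): 1.5 min

- which of these there is most of at the end, counted by the substrate in it, Wednesday's (open intermediate / product / substrate)
- which of these there is most of at the end, counted by the substrate in it, Monday's (open intermediate / product / substrate)
- which of these there is most of at the end, counted by the substrate in it, Friday's (open intermediate / product / substrate)
- the largest of these amounts at the end, in percent of the substrate charged, Wednesday's
- the largest of these amounts at the end, in percent of the substrate charged, Monday's
- the largest of these amounts at the end, in percent of the substrate charged, Friday's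

Start with the reagent. In Wednesday's flask its filling half-life of 3.29 s is far shorter than the substrate's 3.8 min, so I take c(reagent) as 4.8 mM. Catalyst intermediate then goes on at 5.47 /s and back at 0.0965 /s, so nearly all of it gives product. That leaves substrate and open intermediate each used at a constant times c(free catalyst), with the second constant 4.93 times the first. So I reckon with one number:

θ = 60.6 /M/s × catalyst charged × time

Wednesday's 0.273, Monday's 0.545, Friday's 1.09

Call θ, that constant times catalyst charged times time, the catalyst clock.

First round, with the whole charge taken as free, for Wednesday's:

c(open intermediate) = c(substrate charged) × (exp(−θ) − exp(−4.93θ)) / (4.93 − 1) = 1.27 mM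

Put that back in. Catalyst intermediate over free catalyst is 0.0684, so the free share, the resting state of the catalyst, is 93.6%. Second round, with fθ in place of θ:

Wednesday's: substrate 77.5%, product 10.0%

Monday's: substrate 60.0%, product 26.8%

Friday's: substrate 36.0%, product 55.0%

By this reckoning product is behind substrate on Monday's clock and ahead on Friday's. So the crossing lies somewhere between a clock of 0.545 and one of 1.09; a next run that reaches Friday's reading has product in the lead by this reckoning, one that stops short of it may too, and you may pay for the clock in time or in catalyst.

The forecast, working from “two roughly first-order steps in series”, says substrate at 77.2% for Wednesday's, substrate at 59.9% for Monday's and product at 55% for Friday's. My numbers lie close to these but are not the same.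

The simulation gives substrate at 77.0% for Wednesday's, substrate at 59.7% for Monday's and product at 55.1% for Friday's.

Wednesday's clock of 0.273 with a free share of 93.6% gave 77.5% substrate, and the flask holds 77.0%, with free catalyst at 93.5%. Now take the neighbour: Wednesday's flask with 2 mol% of free catalyst, stopped at 1.5 min. Its clock reads 1.09, level with Friday's, so the reckoning gives substrate 36.0% and product 55.0% there too. That flask held 35.9% substrate, with reagent at 4.55 mM, and product held most, 54.8%.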